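The ratio of substrate to open intermediate on the flat top of the eta run, 13% to 63% at 2.00 min, is where I start with your quick number and with your hunch that the closed flask, blue, is hard to beat.

| setting | eta | epsilon | blue | red | violet | green |
|---|---|---|---|---|---|---|
| substrate | 19 mM | 19 mM | 19 mM | 19 mM | 19 mM (fed, over 4.00 min) | 19 mM |
| partner | 20.9 mM | 42 mM | 20.9 mM | 20.9 mM (fed, over 4.00 min) | 20.9 mM | 20.9 mM |
| remark | run made earlier | run made earlier | everything together in a closed stirred flask, run for 4.0 min | all but partner at the start; partner goes in evenly over 4.00 min, the run ends at 4.0 min | a stirred flask in which substrate is dosed at a steady rate over 4.00 min without added volume, worked up at 4.0 min | one stirred flow tank at steady state, fed with the mixture as stated, mean residence time 4.0 min |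
| time |  |  | 4.0 min | 4.0 min | 4.0 min |  |

- eta (time / min: open intermediate / %, target / %, substrate / %): 0.500: 36, 3, 61; 1.00: 58, 0, 35; 1.33: 63, 0, 29; 2.00: 63, 3, 13; 2.50: 64, 4, 8
- epsilon (time / s: open intermediate / %, target / %, substrate / %): 10.0: 17, 2, 85; 15.0: 22, 2, 81; 20.0: 25, 4, 72; 25.0: 29, 2, 63

(each reading ± 2 percentage points)

* the set-up with the highest amount of open intermediate at the outlet or at the end, in percent of the substrate put in ("none" if the first two lie within 2 percentage points) (blue / red / violet / green / none)
* amount of open intermediate at the outlet or at the end, in percent of the substrate put in, blue
* amount of open intermediate at the outlet or at the end, in percent of the substrate put in, red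
* amount of open intermediate at the outlet or at the end, in percent of the substrate put in, violet
* amount of open intermediate at the outlet or at the end, in percent of the substrate put in, green

- the stated concentrations are those of everything mixed, before any reaction; amounts are the same in each set-up
- the numbers in the tables scatter with a standard deviation of 2 percentage points
- the feed brings no volume worth counting
- the earlier runs were made in a closed, stirred flask

In the eta run the substrate is down to 8% at 2.50 min, which reads as an opening constant of 1.01 /min. I read the flat top as a crossing: up to it the open intermediate climbs, on it I take opening and loss as equal, and past it I expect the open intermediate to fall. So the opening constant times that ratio gives 0.208 /min, my loss constant, a pseudo-first-order constant for the going of open intermediate, read from scattered readings. Blue at 4.0 min stands later than the crossing at 2.00 min, and the two constants run in sequence give me 52.5% for blue, which is the number I commit to.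

The forecast says blue 51%, red 52%, violet 54% and green 43%, and it names violet as best. Its blue stands below mine, and it warns: “The data cannot show whether this loss depends on partner”.

The flask gives red as best, at 57.5%, against blue 53.3%, violet 53.4% and green 42.6%.

    substrate + target → side product B (k = 0.170 /M/s)
    partner → second intermediate (k = 0.00250 /s)
    open intermediate + second intermediate → target (k = 0.130 /M/s)
    substrate → open intermediate (k = 0.0160 /s)
    open intermediate → side product A (k = 0.00270 /s)

Red ends with 3.23% of target where blue ends with 8.48%, while side product A stands at 37.0% in red and 35.8% in blue. At 0.208 /min, red's lead over blue is worth 0.365 min of fall. Read red later, at 6.00 min: the loss constant takes its 57.5% down to 37.9%, and the computed flask holds 39.1%.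

The numbers in the tables were generated by integration on assumed constants; the scatter is artificial.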